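**Retrosynthetic overview**

- The target is epiafzelechin-(4β→8)-epicatechin-(4β→8)-catechin. The last C–C disconnection is the upper interflavan bond (C-4 of the epiafzelechin unit to C-8 of the epicatechin unit): a Friedel–Crafts union of a 4-alkoxy epiafzelechin benzyl ether with a benzylated epicatechin–catechin dimer.
- Key disconnection: ring C of the lower catechin unit is opened at C-4–C-4a and at O-1–C-2. This leaves a phenol that hangs on C-4 of the epicatechin unit and a trans-2,3-epoxy aldehyde (C-4 as CHO, C-3/C-2 as the epoxide). A titanium-templated [3+3] annulation joins both bonds in one operation; the extra C-4 hydroxyl is removed afterwards.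
- Enabling feature: ring A of the lower unit is a phloroglucinol ring. Its C-8a oxygen and the neighbouring carbon C-4a (ortho/para to three oxygens) form an O,C-1,3-dinucleophile. C-2 is benzylic to the electron-rich catechol ring B and C-3 bears oxygen, so C-4/C-3/C-2 map onto an epoxy aldehyde 1,3-dielectrophile.
- The phenol is attached by Friedel–Crafts arylation of an epicatechin C-4 cation with 3,5-bis(benzyloxy)phenol. Its single free hydroxyl dictates that the later ring closure gives the 4→8 isomer.
- Ring order: rings A–C of the upper and middle units are bought; ring A of the lower unit is attached as a phenol, then its ring C is closed (ring B arrives with the epoxide). C-2/C-3 of the lower unit come from one catalytic epoxidation; both C-4 centres come from substrate control.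

Key step: step 6

Assumption: (−)-epiafzelechin, like (−)-epicatechin, is taken as a purchasable catalogue flavan-3-ol; the C-4 carbinol centre created in step 6 is formed without control, which is harmless because it becomes CH2 in step 7.

**Step 1**
Reactants: 1 (−)-epicatechin; 2 benzyl bromide
Product: 3 5,7,3',4'-tetra-O-benzyl-(−)-epicatechin
Conditions: BnBr (4.4 equiv), K2CO3 (5 equiv), DMF, 0 °C to rt
Reagents that add atoms: benzyl bromide 2, BrCc1ccccc1
Why: Williamson etherification of the four acidic phenolic hydroxyls in preference to the secondary C-3 alcohol under weak-base conditions, with no stereocentre touched.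

**Step 2**
Reactants: 3 5,7,3',4'-tetra-O-benzyl-(−)-epicatechin; 4 2-ethoxyethanol
Product: 5 5,7,3',4'-tetra-O-benzyl-4β-(2-ethoxyethoxy)epicatechin
Conditions: DDQ (2,3-dichloro-5,6-dicyano-1,4-benzoquinone, 2 equiv), 2-ethoxyethanol (5 equiv), CH2Cl2, rt
Reagents that add atoms: 2-ethoxyethanol 4, CCOCCO
Why: DDQ benzylic oxidation removes hydride from C-4, which is benzylic to the dioxygenated ring A, and the alcohol should trap the cation on the face trans to the C-3 hydroxyl (oxidative etherification established for benzylated flavan-3-ols).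

**Step 3**
Reactants: 5 5,7,3',4'-tetra-O-benzyl-4β-(2-ethoxyethoxy)epicatechin; 6 3,5-bis(benzyloxy)phenol
Product: 7 4β-[2,4-bis(benzyloxy)-6-hydroxyphenyl]-5,7,3',4'-tetra-O-benzylepicatechin
Conditions: 6 (3 equiv), Me3SiOSO2CF3 (0.2 equiv), CH2Cl2, −78 to −40 °C
Reagents that add atoms: none
Why: Friedel–Crafts arylation of the C-4 benzylic cation by the phloroglucinol-type phenol, expected at the carbon ortho to the hydroxyl (two equivalent sites flanked by OH and OBn, favoured statistically and sterically over the single site between two benzyloxy groups), with the aryl group entering on the β face trans to the C-3 hydroxyl as is general for 2,3-cis flavan-4-yl cations.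

**Step 4**
Reactants: 8 3,4-bis(benzyloxy)benzaldehyde; 9 (triphenylphosphoranylidene)acetaldehyde
Product: 10 (E)-3-[3,4-bis(benzyloxy)phenyl]prop-2-enal
Conditions: 9 (1.1 equiv), toluene, 80 °C
Reagents that add atoms: (triphenylphosphoranylidene)acetaldehyde 9, O=CC=P(c1ccccc1)(c1ccccc1)c1ccccc1
Why: Wittig olefination with a stabilised formyl ylide should give the (E)-enal selectively as a two-carbon homologation.

**Step 5**
Reactants: 10 (E)-3-[3,4-bis(benzyloxy)phenyl]prop-2-enal; 11 hydrogen peroxide
Product: 12 (2R,3S)-3-[3,4-bis(benzyloxy)phenyl]oxirane-2-carbaldehyde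
Conditions: (R)-2-{bis[3,5-bis(trifluoromethyl)phenyl](trimethylsilyloxy)methyl}pyrrolidine (10 mol %), 35% aq. H2O2 (1.3 equiv), CH2Cl2, rt; used at once
Reagents that add atoms: hydrogen peroxide 11, OO
Why: Iminium-catalysed organocatalytic epoxidation of an enal with a diarylprolinol silyl ether, in which hydroperoxide adds to C-β and the enamine closes onto the O–O bond on the same face; the (R)-catalyst is chosen because its diaryl(silyloxy)methyl group leaves the Re face of C-β open, so the trans-(2R,3S)-epoxide should result and both stereocentres of the future lower unit are set here.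

**Step 6**
Reactants: 7 4β-[2,4-bis(benzyloxy)-6-hydroxyphenyl]-5,7,3',4'-tetra-O-benzylepicatechin; 12 (2R,3S)-3-[3,4-bis(benzyloxy)phenyl]oxirane-2-carbaldehyde
Product: 15 5,7,3',4'-tetra-O-benzylepicatechin-(4β→8)-(2R,3S)-5,7,3',4'-tetra-O-benzylflavan-3,4-diol, via aryloxytitanium isopropoxide 13 (not isolated), via epoxy carbinol cyclic titanate 14 (not isolated)
Conditions: Ti(OiPr)4 (2.2 equiv), toluene, rt, then evaporation of iPrOH; 12 (1.3 equiv), CH2Cl2, −20 °C to rt; aq. KNaC4H4O6 work-up
Reagents that add atoms: none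
Why: Proposed new method: the aryloxytitanium triisopropoxide formed from the single free phenol binds the aldehyde of 12 at titanium and delivers it through a six-membered cyclic transition state to the only free carbon ortho to that oxygen (the future C-4a), which forges C-4–C-4a; the resulting cyclic titanate is a titanium-bound 2,3-epoxy alcohol whose distal benzylic C–O bond is activated, and the aryloxide oxygen then opens it to make O-1–C-2. The closest known reaction types are the ortho-specific hydroxyalkylation of titanium and magnesium phenoxides by α-oxygenated aldehydes (a templated Friedel–Crafts reaction), the Ti(OiPr)4-mediated opening of 2,3-epoxy alcohols at the carbon remote from the carbinol, and the 6-endo cyclisation of phenols onto aryl epoxides to give trans-flavan-3-ols; their merger in one flask on an epoxy aldehyde is the untested part. Ring C of the lower unit closes by 6-endo-tet opening of the epoxide at its benzylic carbon with inversion. C-3 (S) is the untouched C-2 of the epoxide and C-2 (R) arises by inversion of the epoxide C-3, so both derive from the catalyst-set epoxide of step 5 and the 2,3-trans (catechin) relationship follows from the trans epoxide, while the C-4 carbinol centre is uncontrolled and is deleted in step 7. The step needs C-attack at one defined ring position and 6-endo rather than 5-exo opening: the first is secured because the only unprotected phenol of 7 leaves a single ortho carbon for the titanium-templated attack (which also fixes the 4→8 connectivity), the second by the cation-stabilising 3,4-bis(benzyloxy)phenyl group on the benzylic epoxide carbon together with chelation of titanium between the C-4 alkoxide and the epoxide oxygen. The aldehyde group keeps the electron-rich epoxide deactivated until the C–C bond has been made, which orders the two bond formations.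

**Step 7**
Reactants: 15 5,7,3',4'-tetra-O-benzylepicatechin-(4β→8)-(2R,3S)-5,7,3',4'-tetra-O-benzylflavan-3,4-diol
Product: 16 5,7,3',4'-tetra-O-benzylepicatechin-(4β→8)-5,7,3',4'-tetra-O-benzylcatechin
Conditions: Et3SiH (5 equiv), CF3CO2H (3 equiv), CH2Cl2, −40 °C
Reagents that add atoms: none
Why: Ionic hydrogenation, in which acid ionises the C-4 carbinol that is benzylic to the 5,7-dioxygenated ring A and triethylsilane should deliver hydride to the cation faster than any arene can attack it, giving the C-4 methylene without touching C-2 or C-3.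

**Step 8**
Reactants: 17 (−)-epiafzelechin; 2 benzyl bromide
Product: 18 5,7,4'-tri-O-benzyl-(−)-epiafzelechin
Conditions: BnBr (3.3 equiv), K2CO3 (4 equiv), DMF, 0 °C to rt
Reagents that add atoms: benzyl bromide 2, BrCc1ccccc1
Why: Williamson etherification of the three phenolic hydroxyls, leaving the C-3 alcohol and both stereocentres untouched.

**Step 9**
Reactants: 18 5,7,4'-tri-O-benzyl-(−)-epiafzelechin; 4 2-ethoxyethanol
Product: 19 5,7,4'-tri-O-benzyl-4β-(2-ethoxyethoxy)epiafzelechin
Conditions: DDQ (2 equiv), 2-ethoxyethanol (5 equiv), CH2Cl2, rt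
Reagents that add atoms: 2-ethoxyethanol 4, CCOCCO
Why: DDQ benzylic oxidation at C-4 with capture of the cation by the alcohol trans to the C-3 hydroxyl, as in step 2.

**Step 10**
Reactants: 19 5,7,4'-tri-O-benzyl-4β-(2-ethoxyethoxy)epiafzelechin; 16 5,7,3',4'-tetra-O-benzylepicatechin-(4β→8)-5,7,3',4'-tetra-O-benzylcatechin
Product: 20 5,7,4'-tri-O-benzylepiafzelechin-(4β→8)-5,7,3',4'-tetra-O-benzylepicatechin-(4β→8)-5,7,3',4'-tetra-O-benzylcatechin
Conditions: 16 (2 equiv, excess recovered), Me3SiOSO2CF3 (0.2 equiv), CH2Cl2, −78 °C, then Et3N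
Reagents that add atoms: none
Why: Friedel–Crafts coupling of a flavan-4-yl cation with a flavan nucleophile (the standard procyanidin chain extension), in which C-8 of the epicatechin unit of 16 should react as the most accessible free ring position (both C-6 sites lie between two benzyloxy groups and the lower C-8 is substituted) and the bond should form on the β face, trans to the C-3 hydroxyl of the 2,3-cis cation.

**Step 11**
Reactants: 20 5,7,4'-tri-O-benzylepiafzelechin-(4β→8)-5,7,3',4'-tetra-O-benzylepicatechin-(4β→8)-5,7,3',4'-tetra-O-benzylcatechin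
Product: 21 epiafzelechin-(4β→8)-epicatechin-(4β→8)-catechin (CNP0158921.1)
Conditions: H2 (1 atm), Pd(OH)2/C, THF/MeOH/H2O, rt
Reagents that add atoms: none
Why: Hydrogenolysis of the eleven benzyl ethers under neutral conditions, which should leave the interflavan bonds and all eight stereocentres unchanged.

**Compound list**

1 | (−)-epicatechin, (2R,3R)-2-(3,4-dihydroxyphenyl)chromane-3,5,7-triol | Oc1cc(O)c2c(c1)O[C@H](c1ccc(O)c(O)c1)[C@H](O)C2 | starting material
2 | benzyl bromide | BrCc1ccccc1 | starting material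
3 | 5,7,3',4'-tetra-O-benzyl-(−)-epicatechin (2R,3R) | c1c(OCc2ccccc2)cc(OCc2ccccc2)c2c1O[C@H](c1ccc(OCc3ccccc3)c(OCc3ccccc3)c1)[C@H](O)C2 | intermediate
4 | 2-ethoxyethanol | CCOCCO | starting material
5 | 5,7,3',4'-tetra-O-benzyl-4β-(2-ethoxyethoxy)epicatechin (2,3-cis; 4-alkoxy trans to 3-OH) | c1c(OCc2ccccc2)cc(OCc2ccccc2)c2c1O[C@H](c1ccc(OCc3ccccc3)c(OCc3ccccc3)c1)[C@H](O)[C@H]2OCCOCC | intermediate
6 | 3,5-bis(benzyloxy)phenol | Oc1cc(OCc2ccccc2)cc(OCc2ccccc2)c1 | starting material
7 | 4β-[2,4-bis(benzyloxy)-6-hydroxyphenyl]-5,7,3',4'-tetra-O-benzylepicatechin (2,3-cis; aryl trans to 3-OH) | c1c(OCc2ccccc2)cc(OCc2ccccc2)c2c1O[C@H](c1ccc(OCc3ccccc3)c(OCc3ccccc3)c1)[C@H](O)[C@H]2c1c(O)cc(OCc2ccccc2)cc1OCc1ccccc1 | intermediate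
8 | 3,4-bis(benzyloxy)benzaldehyde | O=Cc1ccc(OCc2ccccc2)c(OCc2ccccc2)c1 | starting material
9 | (triphenylphosphoranylidene)acetaldehyde | O=CC=P(c1ccccc1)(c1ccccc1)c1ccccc1 | starting material
10 | (E)-3-[3,4-bis(benzyloxy)phenyl]prop-2-enal | O=C/C=C/c1ccc(OCc2ccccc2)c(OCc2ccccc2)c1 | intermediate
11 | hydrogen peroxide | OO | starting material
12 | (2R,3S)-3-[3,4-bis(benzyloxy)phenyl]oxirane-2-carbaldehyde (trans) | O=C[C@@H]1O[C@H]1c1ccc(OCc2ccccc2)c(OCc2ccccc2)c1 | intermediate
13 | bis(triisopropoxytitanium) derivative of 7 (aryloxide and C-3 alkoxide) | c1c(OCc2ccccc2)cc(OCc2ccccc2)c2c1O[C@H](c1ccc(OCc3ccccc3)c(OCc3ccccc3)c1)[C@H](O[Ti](OC(C)C)(OC(C)C)OC(C)C)[C@H]2c1c(O[Ti](OC(C)C)(OC(C)C)OC(C)C)cc(OCc2ccccc2)cc1OCc1ccccc1 | intermediate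
14 | cyclic diisopropoxytitanium aryloxide–alkoxide of the ortho-hydroxyalkylated epoxy carbinol (epoxide 2,3-trans intact; carbinol carbon as epimer mixture) | c1c(OCc2ccccc2)cc(OCc2ccccc2)c2c1O[C@H](c1ccc(OCc3ccccc3)c(OCc3ccccc3)c1)[C@H](O[Ti](OC(C)C)(OC(C)C)OC(C)C)[C@H]2c1c2O[Ti](OC(C)C)(OC(C)C)OC([C@@H]3O[C@H]3c3ccc(OCc4ccccc4)c(OCc4ccccc4)c3)c2c(OCc2ccccc2)cc1OCc1ccccc1 | intermediate
15 | 5,7,3',4'-tetra-O-benzylepicatechin-(4β→8)-(2R,3S)-5,7,3',4'-tetra-O-benzylflavan-3,4-diol (lower unit 2,3-trans; C-4 carbinol as epimer mixture) | c1c(OCc2ccccc2)cc(OCc2ccccc2)c2c1O[C@H](c1ccc(OCc3ccccc3)c(OCc3ccccc3)c1)[C@H](O)[C@H]2c1c(OCc2ccccc2)cc(OCc2ccccc2)c2c1O[C@H](c1ccc(OCc3ccccc3)c(OCc3ccccc3)c1)[C@@H](O)C2O | intermediate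
16 | 5,7,3',4'-tetra-O-benzylepicatechin-(4β→8)-5,7,3',4'-tetra-O-benzylcatechin (octa-O-benzyl procyanidin B1) | c1c(OCc2ccccc2)cc(OCc2ccccc2)c2c1O[C@H](c1ccc(OCc3ccccc3)c(OCc3ccccc3)c1)[C@H](O)[C@H]2c1c(OCc2ccccc2)cc(OCc2ccccc2)c2c1O[C@H](c1ccc(OCc3ccccc3)c(OCc3ccccc3)c1)[C@@H](O)C2 | intermediate
17 | (−)-epiafzelechin, (2R,3R)-2-(4-hydroxyphenyl)chromane-3,5,7-triol | Oc1ccc([C@H]2Oc3cc(O)cc(O)c3C[C@H]2O)cc1 | starting material
18 | 5,7,4'-tri-O-benzyl-(−)-epiafzelechin (2R,3R) | c1ccccc1COc1ccc([C@H]2Oc3cc(OCc4ccccc4)cc(OCc4ccccc4)c3C[C@H]2O)cc1 | intermediate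
19 | 5,7,4'-tri-O-benzyl-4β-(2-ethoxyethoxy)epiafzelechin (2,3-cis; 4-alkoxy trans to 3-OH) | c1ccccc1COc1ccc([C@H]2Oc3cc(OCc4ccccc4)cc(OCc4ccccc4)c3[C@H](OCCOCC)[C@H]2O)cc1 | intermediate
20 | 5,7,4'-tri-O-benzylepiafzelechin-(4β→8)-5,7,3',4'-tetra-O-benzylepicatechin-(4β→8)-5,7,3',4'-tetra-O-benzylcatechin (undeca-O-benzyl ether of the target) | c1ccccc1COc1ccc([C@H]2Oc3cc(OCc4ccccc4)cc(OCc4ccccc4)c3[C@H](c3c(OCc4ccccc4)cc(OCc4ccccc4)c4c3O[C@H](c3ccc(OCc5ccccc5)c(OCc5ccccc5)c3)[C@H](O)[C@H]4c3c(OCc4ccccc4)cc(OCc4ccccc4)c4c3O[C@H](c3ccc(OCc5ccccc5)c(OCc5ccccc5)c3)[C@@H](O)C4)[C@H]2O)cc1 | intermediate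
21 | epiafzelechin-(4β→8)-epicatechin-(4β→8)-catechin (CNP0158921.1) | Oc1ccc([C@H]2Oc3cc(O)cc(O)c3[C@H](c3c(O)cc(O)c4c3O[C@H](c3ccc(O)c(O)c3)[C@H](O)[C@H]4c3c(O)cc(O)c4c3O[C@H](c3ccc(O)c(O)c3)[C@@H](O)C4)[C@H]2O)cc1 | target

**Step count and risks**

Total step count: 11. Longest linear sequence: 7 steps (1 → 3 → 5 → 7 → 15 → 16 → 20 → 21).

Steps most likely to fail:

Step 6 (proposed new method). The hindered aryloxytitanium species may not add to the aldehyde at the ortho carbon. The epoxide may also open before the C–C bond forms, or by 5-exo attack. The newly formed benzylic C-4 carbinol may ionise under the Lewis acid and alkylate another arene. Fallback with known chemistry: the lower unit is bought instead of built. (+)-Catechin is benzylated with benzyl bromide 2 (K2CO3, DMF) to 5,7,3',4'-tetra-O-benzyl-(+)-catechin F1. The electrophile 5 is then condensed with an excess of F1 (Me3SiOSO2CF3, CH2Cl2, −78 °C), the long-established flavan-4-yl cation coupling that attacks C-8 of the catechin nucleophile on the β face of the cation. This fallback sets out from 5 and comes back to the route at 16; steps 3 to 7 are bypassed.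

Step 3. The C-4 cation may be captured para to the phenol hydroxyl or at the phenol oxygen, and it may self-condense through its own ring A. Fallback: the order of events is reversed, and the lower flavan is grown on the phenol before the interflavan bond is made. Phenol 6 is converted with Ti(OiPr)4 into its aryloxytitanium triisopropoxide F2. This is annulated with 12 under the conditions of step 6, through the cyclic titanate of the ortho-hydroxyalkylated epoxy carbinol F3, to give monomeric (2R,3S)-5,7,3',4'-tetra-O-benzylflavan-3,4-diol F4. Ionic hydrogenation as in step 7 (Et3SiH, CF3CO2H) should then give the tetra-O-benzyl-(+)-catechin F1 described above. Its coupling with 5 (Me3SiOSO2CF3, CH2Cl2, −78 °C), whose C-8 selectivity is established, returns to the route. This fallback sets out from 6 and 12, uses 5, and comes back at 16.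

Step 5. Iminium formation from the electron-rich enal may be slow, so the uncatalysed background epoxidation may erode enantioselectivity. The labile benzylic epoxide may also be opened by water or peroxide during the reaction. Fallback: the epoxide is made at the alcohol oxidation level. Enal 10 is reduced under Luche conditions (NaBH4, CeCl3·7H2O, MeOH, 0 °C) to (E)-3-[3,4-bis(benzyloxy)phenyl]prop-2-en-1-ol F5. Sharpless asymmetric epoxidation (Ti(OiPr)4, L-(+)-diisopropyl tartrate, tBuOOH, 4 Å molecular sieves, CH2Cl2, −20 °C) should give [(2S,3S)-3-[3,4-bis(benzyloxy)phenyl]oxiran-2-yl]methanol F6. Parikh–Doering oxidation (SO3·pyridine, DMSO, iPr2NEt, 0 °C) then gives the aldehyde. This fallback sets out from 10 and comes back at 12.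

**Further compounds**

F1 | step 6 | 5,7,3',4'-tetra-O-benzyl-(+)-catechin (2R,3S) | c1c(OCc2ccccc2)cc(OCc2ccccc2)c2c1O[C@H](c1ccc(OCc3ccccc3)c(OCc3ccccc3)c1)[C@@H](O)C2
F2 | step 3 | [3,5-bis(benzyloxy)phenoxy]titanium triisopropoxide | CC(C)O[Ti](OC(C)C)(OC(C)C)Oc1cc(OCc2ccccc2)cc(OCc2ccccc2)c1
F3 | step 3 | cyclic diisopropoxytitanium aryloxide–alkoxide of the ortho-hydroxyalkylated epoxy carbinol from 6 and 12 (carbinol carbon as epimer mixture) | CC(C)O[Ti]1(OC(C)C)Oc2cc(OCc3ccccc3)cc(OCc3ccccc3)c2C(O1)[C@@H]1O[C@H]1c1ccc(OCc2ccccc2)c(OCc2ccccc2)c1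
F4 | step 3 | (2R,3S)-5,7,3',4'-tetra-O-benzylflavan-3,4-diol (2,3-trans; C-4 carbinol as epimer mixture) | c1c(OCc2ccccc2)cc(OCc2ccccc2)c2c1O[C@H](c1ccc(OCc3ccccc3)c(OCc3ccccc3)c1)[C@@H](O)C2O
F5 | step 5 | (E)-3-[3,4-bis(benzyloxy)phenyl]prop-2-en-1-ol | OC/C=C/c1ccc(OCc2ccccc2)c(OCc2ccccc2)c1
F6 | step 5 | [(2S,3S)-3-[3,4-bis(benzyloxy)phenyl]oxiran-2-yl]methanol | OC[C@@H]1O[C@H]1c1ccc(OCc2ccccc2)c(OCc2ccccc2)c1
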